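Ring A, with its alternating C–OH, C–O–aryl and C–alkyl carbons, is the imprint of a vinylketene plus a heteroatom-substituted alkyne, so it is built while the 22-membered ring closes. The precursor is an open chain on ring B with two alkynyl ethers. The ethyl ether has β-hydrogens and sheds ethylene on heating to give the vinylketene. The aryl ether, whose oxygen is already the hindered O between rings A and B, cannot fragment and traps it. One thermal, Danheiser-type operation forms the macrocycle, ring A, the diaryl ether and the free phenol. No ring is closed afterwards. The para ketone on ring B, needed for assembly, finally gives the (R)-carbinol by asymmetric transfer hydrogenation.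

Key step: step 6

Assumption: the carbinol carbon of the target is read as (R) (OH > ring B carbon > CH2 > H). 15-Hexadecynoic acid, ethoxyacetylene (hexane solution) and 4-bromo-2,6-dimethoxyphenol are taken as purchasable.

Step 1
Reactants: 1 15-hexadecynoic acid
Product: 2 15-iodohexadec-15-enoic acid
Conditions: NaI, Me3SiCl, H2O (0.5 equiv per Me3SiCl), MeCN, rt
Reagents that add atoms: sodium iodide, [Na+].[I-]
Why: Markovnikov hydroiodination: HI made in situ from NaI, Me3SiCl and water protonates the terminal alkyne carbon and iodide adds to the internal one, which gives the 2-iodoalk-1-ene while the carboxylic acid stays untouched.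

Step 2
Reactants: 2 15-iodohexadec-15-enoic acid
Product: 4 15-iodo-N-methoxy-N-methylhexadec-15-enamide, via acyl imidazolide 3 (not isolated)
Conditions: CDI, CH2Cl2, rt; then MeNH(OMe)·HCl, rt
Reagents that add atoms: N,O-dimethylhydroxylamine hydrochloride, CNOC.Cl
Why: Weinreb amide formation through the acyl imidazolide is mild enough for the alkenyl iodide, and the amide is the acyl donor that stops at the ketone stage in step 5.

Step 3
Reactants: 4 15-iodo-N-methoxy-N-methylhexadec-15-enamide; 5 ethoxyacetylene
Product: 8 17-ethoxy-N-methoxy-N-methyl-15-methylideneheptadec-16-ynamide, via lithium ethoxyacetylide 6 (not isolated), via ethoxyethynylzinc chloride 7 (not isolated)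
Conditions: 5, n-BuLi, THF, −78 °C; ZnCl2, 0 °C; then 4, Pd(PPh3)4 (5 mol%), THF, rt
Reagents that add atoms: none
Why: Negishi coupling: the alkenyl iodide adds oxidatively to zerovalent palladium, the alkynylzinc reagent transmetalates and reductive elimination gives the 2-substituted enyne ether, while organozinc reagents do not attack a Weinreb amide.

Step 4
Reactants: 9 4-bromo-2,6-dimethoxyphenol; 10 trichloroethylene
Product: 12 5-bromo-2-{[(E)-1,2-dichloroethenyl]oxy}-1,3-dimethoxybenzene, via dichloroacetylene 11 (not isolated)
Conditions: K2CO3, DMF, 70 °C, closed system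
Reagents that add atoms: none
Why: Base-induced loss of HCl gives dichloroacetylene, to which the phenoxide adds in anti fashion (nucleophilic vinylation), so the hindered C–O bond forms at a slim sp carbon and the (E)-dichlorovinyl ether results.

Step 5
Reactants: 12 5-bromo-2-{[(E)-1,2-dichloroethenyl]oxy}-1,3-dimethoxybenzene; 8 17-ethoxy-N-methoxy-N-methyl-15-methylideneheptadec-16-ynamide
Product: 15 17-ethoxy-1-[4-(ethynyloxy)-3,5-dimethoxyphenyl]-15-methylideneheptadec-16-yn-1-one, via dilithio reagent 13 (not isolated), via tetrahedral chelate 14 (not isolated)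
Conditions: 12 added slowly to n-BuLi (3.0 equiv), THF, −78 to −50 °C; then 8 (0.7 equiv), −78 °C; pH 7 buffer; Et3N-deactivated silica; used at once
Reagents that add atoms: none
Why: Bromine–lithium exchange, together with the standard deprotonation, β-elimination and chlorine–lithium exchange of a dichlorovinyl ether, gives 13, whose more basic aryllithium site acylates first in a Weinreb ketone synthesis (chelate 14 blocks a second addition), while the acetylide is only protonated at the quench and the enyne ether of 8 is inert to organolithiums at low temperature.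

Step 6
Reactants: 15 17-ethoxy-1-[4-(ethynyloxy)-3,5-dimethoxyphenyl]-15-methylideneheptadec-16-yn-1-one
Product: 20 macrocyclic ketone dimethyl ether (22-membered ring; ring A newly formed), via vinylketene 16 (not isolated), via bicyclic cyclobutenone 17 (not isolated), via dienylketene 18 (not isolated), via cyclohexadienone 19 (not isolated)
Conditions: xylenes (dry, degassed, base-washed glassware), 140 °C, 15 added by syringe pump over 12 h to 1 mM final, then 12 h, Ar
Reagents that add atoms: none
Why: Proposed new method: the ethyl alkynyl ether of 15 loses ethylene in a thermal retro-ene reaction to give vinylketene 16, whose carbonyl carbon is attacked by the nucleophilic CH terminus of the aryl alkynyl ether, so that a polar (2+2) cycloaddition gives 17, reversible 4π opening gives 18, and 6π closure to 19 followed by tautomerization gives phenol 20. The closest known reaction types are the Danheiser benzannulation (vinylketene from a cyclobutenone plus an alkoxyacetylene, the classical entry to 5-alkylresorcinol monoethers), the retro-ene release of ketenes from ethyl alkynyl ethers used for macrolactonization, and macrocyclizing carbene complex benzannulations; what is new is their union in one tethered substrate. The 22-membered ring closes end to end through the C–C bond between the ketene α-carbon and the oxygen-bearing alkyne carbon under high dilution, and ring A then closes by disrotatory 6π electrocyclization of the isomer of 18 that holds the ketene and vinyl groups cis. No lasting stereocentre is created, since the sp3 carbon of 17 and the CH2 of 19 end as aromatic CH. Chemoselectivity rests on the β-hydrogens that only the ethyl ether has (the aryl ether cannot fragment, its oxygen stays conjugated to the alkyne because the two ortho methoxy groups twist ring B, and the ketone is inert to ketenes without a Lewis acid); regioselectivity rests on the polarity match, which gives the 1,3,5-pattern even if the partners combine in a (4+2) sense; ring formation is favoured over oligomerization by slow addition into hot solvent, where the ketene is released a little at a time.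

Step 7
Reactants: 20 macrocyclic ketone dimethyl ether
Product: 21 macrocyclic trihydroxy ketone
Conditions: BBr3 (6 equiv), CH2Cl2, −78 to 0 °C; then ice water
Reagents that add atoms: none
Why: Lewis acid demethylation of aryl methyl ethers with BBr3 is placed at the ketone stage because the diaryl ether, aryl ketone and alkyl chain are inert to it, whereas a benzylic alcohol would ionize.

Step 8
Reactants: 21 macrocyclic trihydroxy ketone
Product: 22 gravicycle, the (R)-alcohol
Conditions: RuCl[(R,R)-TsDPEN](p-cymene) (2 mol%), HCO2H–Et3N (5:2), THF, 40 °C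
Reagents that add atoms: none
Why: Noyori asymmetric transfer hydrogenation: the (R,R)-TsDPEN ruthenium hydride delivers H to the Si face of the aryl alkyl ketone through the six-membered NH/RuH transition state oriented by the CH/π contact between p-cymene and ring B, which sets the single stereocentre as (R), and no later step can scramble it.

Compound list
1 | 15-hexadecynoic acid | C#CCCCCCCCCCCCCCC(=O)O | starting material
2 | 15-iodohexadec-15-enoic acid | C=C(I)CCCCCCCCCCCCCC(=O)O | intermediate
3 | acyl imidazolide, 1-(imidazol-1-yl)-15-iodohexadec-15-en-1-one (not isolated) | C=C(I)CCCCCCCCCCCCCC(=O)n1ccnc1 | intermediate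
4 | 15-iodo-N-methoxy-N-methylhexadec-15-enamide | C=C(I)CCCCCCCCCCCCCC(=O)N(C)OC | intermediate
5 | ethoxyacetylene | C#COCC | starting material
6 | lithium ethoxyacetylide (not isolated) | [Li]C#COCC | intermediate
7 | ethoxyethynylzinc chloride (not isolated) | Cl[Zn]C#COCC | intermediate
8 | 17-ethoxy-N-methoxy-N-methyl-15-methylideneheptadec-16-ynamide | CCOC#CC(=C)CCCCCCCCCCCCCC(=O)N(C)OC | intermediate
9 | 4-bromo-2,6-dimethoxyphenol | COc1cc(Br)cc(OC)c1O | starting material
10 | trichloroethylene | ClC=C(Cl)Cl | starting material
11 | dichloroacetylene (not isolated) | ClC#CCl | intermediate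
12 | 5-bromo-2-{[(E)-1,2-dichloroethenyl]oxy}-1,3-dimethoxybenzene | COc1cc(Br)cc(OC)c1O/C(Cl)=C\Cl | intermediate
13 | dilithio reagent, {4-[(lithioethynyl)oxy]-3,5-dimethoxyphenyl}lithium (not isolated) | [Li]C#COc1c(OC)cc([Li])cc1OC | intermediate
14 | tetrahedral chelate, lithium alkoxide of the aryl/N-methoxy-N-methyl hemiaminal with the acetylide still lithiated, racemic (not isolated) | [Li]C#COc1c(OC)cc(cc1OC)C(O[Li])(N(C)OC)CCCCCCCCCCCCCC(=C)C#COCC | intermediate
15 | 17-ethoxy-1-[4-(ethynyloxy)-3,5-dimethoxyphenyl]-15-methylideneheptadec-16-yn-1-one | C#COc1c(OC)cc(cc1OC)C(=O)CCCCCCCCCCCCCC(=C)C#COCC | intermediate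
16 | vinylketene, 17-[4-(ethynyloxy)-3,5-dimethoxyphenyl]-3-methylideneheptadec-1-ene-1,17-dione (not isolated) | C#COc1c(OC)cc(cc1OC)C(=O)CCCCCCCCCCCCCC(=C)C=C=O | intermediate
17 | bicyclic cyclobutenone, 3-aryloxy-4-(alk-1-en-2-yl)cyclobut-2-en-1-one whose aryl group (ring B) and alkenyl group are tied by C(=O)(CH2)13, racemic (not isolated) | O=C1C=C2Oc3c(OC)cc(cc3OC)C(=O)CCCCCCCCCCCCCC(=C)C12 | intermediate
18 | dienylketene, macrocyclic enol ether with ketenyl and 1-methylidene groups cis on the ring C=C (not isolated) | O=C=C/C1=C\C(=C)CCCCCCCCCCCCCC(=O)c2cc(OC)c(O1)c(OC)c2 | intermediate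
19 | cyclohexadienone, 3-aryloxy-5-alkylcyclohexa-2,4-dien-1-one keto tautomer of 20 (not isolated) | O=C1C=C2C=C(C1)CCCCCCCCCCCCCC(=O)c1cc(OC)c(O2)c(OC)c1 | intermediate
20 | macrocyclic ketone dimethyl ether: ring A (benzene with OH, O-aryl and alkyl at 1,3,5) and ring B (1-acyl-3,5-dimethoxy-4-aryloxybenzene) joined by the ether O and by C(=O)(CH2)13 | Oc1cc2cc(c1)Oc1c(OC)cc(cc1OC)C(=O)CCCCCCCCCCCCC2 | intermediate
21 | macrocyclic trihydroxy ketone (as 20, with both OMe of ring B as OH) | Oc1cc2cc(c1)Oc1c(O)cc(cc1O)C(=O)CCCCCCCCCCCCC2 | intermediate
22 | gravicycle, (R)-configured benzylic alcohol | Oc1cc2cc(c1)Oc1c(O)cc(cc1O)[C@H](O)CCCCCCCCCCCCC2 | target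

Total step count: 8. Longest linear sequence: 7 (steps 1, 2, 3, 5, 6, 7, 8, starting from 1).

Steps most likely to fail

Step 6.
- What may go wrong: intermolecular capture of the ketene (oligomerization, acylation of the phenol already formed), hydration of the alkynyl ethers by adventitious water, or a sluggish cycloaddition because the para acyl group lowers the nucleophilicity of the aryl alkynyl ether.
- Fallback idea (from 12, back at 20): ring A is made by the classical intermolecular Danheiser benzannulation at high concentration, and the macrocycle is closed in the chain by ring-closing metathesis.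
- Undec-10-enoyl chloride and MeNH(OMe)·HCl (pyridine, CH2Cl2) should give N-methoxy-N-methylundec-10-enamide F1.
- Compound 12 is turned into 13 as in step 5 and acylated with F1 to give 1-[4-(ethynyloxy)-3,5-dimethoxyphenyl]undec-10-en-1-one F2.
- Pent-4-enylmagnesium bromide is added to purchasable 3-ethoxycyclobut-2-en-1-one, and dilute HCl work-up gives 3-(pent-4-en-1-yl)cyclobut-2-en-1-one F3.
- F2 and F3 in toluene (0.5 M, 80 then 110 °C) should give 1-{4-[3-hydroxy-5-(pent-4-en-1-yl)phenoxy]-3,5-dimethoxyphenyl}undec-10-en-1-one F4.
- Second-generation Grubbs catalyst (CH2Cl2, 1 mM, reflux) should close the macrocyclic alkene F5 as an E/Z mixture, and H2 over Pd/C in EtOAc saturates it to 20.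

Step 5.
- What may go wrong: proton transfer from the dichlorovinyl C–H to the aryllithium site, acylation at the acetylide terminus, or butylation by the butyl halides.
- Fallback idea (from 12 and 8, back at 15): the two metalations are separated.
- n-Bu3MgLi (0.4 equiv, THF, −10 °C) exchanges only the bromine of 12. Addition of 8 should give 1-(4-{[(E)-1,2-dichloroethenyl]oxy}-3,5-dimethoxyphenyl)-17-ethoxy-15-methylideneheptadec-16-yn-1-one F6.
- The ketone is then masked by enolization with LiN(SiMe3)2 (−78 °C). n-BuLi (3.2 equiv, −78 to −50 °C) converts the dichlorovinyl ether, and the buffer quench returns 15.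

Step 8.
- What may go wrong: slow hydride transfer to the electron-rich, phenol-bearing ketone and poor facial selectivity in the macrocycle.
- Fallback idea (from 21, back at 22): the phenols are masked and the reductant is changed.
- t-BuMe2SiCl and imidazole in DMF should give the tris(tert-butyldimethylsilyl) ether of the macrocyclic ketone F7.
- Corey–Bakshi–Shibata reduction with the (S)-Me-CBS oxazaborolidine and BH3·SMe2 (THF, −20 °C) should give the (R)-alcohol tris(silyl) ether F8.
- Bu4NF buffered with AcOH (THF, 0 °C) frees 22.

Further compounds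
F1 | step 6 | N-methoxy-N-methylundec-10-enamide | C=CCCCCCCCCC(=O)N(C)OC
F2 | step 6 | 1-[4-(ethynyloxy)-3,5-dimethoxyphenyl]undec-10-en-1-one | C#COc1c(OC)cc(cc1OC)C(=O)CCCCCCCCC=C
F3 | step 6 | 3-(pent-4-en-1-yl)cyclobut-2-en-1-one | C=CCCCC1=CC(=O)C1
F4 | step 6 | 1-{4-[3-hydroxy-5-(pent-4-en-1-yl)phenoxy]-3,5-dimethoxyphenyl}undec-10-en-1-one | Oc1cc(CCCC=C)cc(c1)Oc1c(OC)cc(cc1OC)C(=O)CCCCCCCCC=C
F5 | step 6 | macrocyclic alkene (20 with one chain CH=CH, E/Z mixture) | Oc1cc2cc(c1)Oc1c(OC)cc(cc1OC)C(=O)CCCCCCCCC=CCCC2
F6 | step 5 | 1-(4-{[(E)-1,2-dichloroethenyl]oxy}-3,5-dimethoxyphenyl)-17-ethoxy-15-methylideneheptadec-16-yn-1-one | CCOC#CC(=C)CCCCCCCCCCCCCC(=O)c1cc(OC)c(O/C(Cl)=C\Cl)c(OC)c1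
F7 | step 8 | tris(tert-butyldimethylsilyl) ether of the macrocyclic ketone | CC(C)(C)[Si](C)(C)Oc1cc2cc(c1)Oc1c(O[Si](C)(C)C(C)(C)C)cc(cc1O[Si](C)(C)C(C)(C)C)C(=O)CCCCCCCCCCCCC2
F8 | step 8 | (R)-alcohol tris(silyl) ether | CC(C)(C)[Si](C)(C)Oc1cc2cc(c1)Oc1c(O[Si](C)(C)C(C)(C)C)cc(cc1O[Si](C)(C)C(C)(C)C)[C@H](O)CCCCCCCCCCCCC2
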